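Atom numbers used throughout (daucane numbering): ring A = C1–C5, ring B = C1, C5, C6–C10; C11–C13 = isopropyl on C4, C14 = methyl on C8, C15 = methyl on C1. Compounds 1–17 are those of the steps below.

## The problem

1. The target is a daucane: a cyclopentane (ring A) trans-fused through the C1–C5 bond to a cycloheptene (ring B, C8=C9). C1 is quaternary, C4 is a tertiary carbinol bearing isopropyl, C6 carries the 4-methoxybenzoate, and C10 is a secondary allylic carbinol.
2. Five stereocentres are contiguous around the ring-fusion bond (C10–C1–C5, with C4 and C6 both on C5). C15 and O4 lie on one face (β); H5, O6 and O10 lie on the other (α).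
3. The trans fusion is the first trap. Closing a ring onto an sp2 C5 from a tether on C1 gives the cis isomer, and with an angular methyl a bicyclic ketone has no reliable preference for trans. C5 must therefore be set while ring A is still monocyclic, where the bulkier substituent on C1 controls it.
4. The second trap is C10. In the bicycle the angular methyl sits over one face of a C10 carbonyl, so a hydride enters anti to it and gives the 10β alcohol. O10 must be set before ring B exists.
5. C4 can be controlled by C5 (addition to a C4 ketone anti to the C5 substituent), and C6 by C5 and C4 together.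
6. Sensitive points: C8=C9 is β,γ to C6 and would conjugate with a C6 ketone; the C4–OH/C6 β-hydroxy relationship invites retro-aldol and dehydration once C6 is a carbonyl; the ester must go on O6 in the presence of O10 and O4.
7. The feature that opens the problem: C10 and C6 both sit on the ring-fusion bond (C10–C1–C5–C6 is a 1,4-dioxygenated unit) and are joined across ring B by C9=C8(C14)–C7, to which C10 is allylic and C6 homoallylic. Ring B is thus a 1,4-dialdehyde allylated twice by a 2-methylallyl 1,3-dianion, once through each terminus.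

## Retrosynthesis

**17 ⇒ 16 ⇒ 14 + 15.** The ester C–O bond at O6 is cut, and O10 is traced back to a silyl ether. Acylating a free triol would require telling two hindered secondary hydroxyls apart. Here 14 has one free secondary hydroxyl (O6), a silylated O10 and an inert tertiary O4. The forward steps are an acylation with 15 and a fluoride deprotection.

**14 ⇒ 13 (key).** The C6–C7 bond of ring B is cut. The neighbouring cuts (C8=C9 by metathesis, C9–C10 by vinyl-metal addition) each need two separately built carbon arms and leave a ring-forming step that creates no stereocentre or an uncontrolled one. Cutting C6–C7 as an allylsilane–aldehyde addition lets one step close ring B, create the C6 carbinol and place C8=C9 with its methyl group. Precursor 13 is monocyclic. The forward reaction must be a 7-endo attack of C7 on the C6 aldehyde with loss of silicon from C9.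

**13 ⇒ 12 ⇒ 11.** The C6 aldehyde is masked as a dimethyl acetal, and the C4–C11 bond (isopropyl) is cut to give ketone 11. Adding isopropyl to a 2,3,3-trisubstituted cyclopentanone is preferred over building C4 earlier, because the C5 substituent and the C1 methyl then both direct the nucleophile to the α-face. The forward reaction needs a non-basic organometallic (cerium) and a C5 centre that is already fixed.

**11 ⇒ 10 ⇒ 9 ⇒ 5 + 6 (through 7).** The C9–C10 bond is cut. A γ-silylallylborane made from silane 6 adds to aldehyde 5, sets C10 under reagent control, and leaves the allylsilane needed for the key step. The linchpin 6 thus supplies C7, C8, C9 and C14 in one reagent. Once this large arm is on C1, the C5 centre (α to the ketone) is equilibrated to the trans arrangement (10 to 11). Aldehyde 5 has ten carbons and one defined stereocentre.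

**5 ⇒ 4 ⇒ 3 ⇒ 1.** The C1–C10 bond (as an alkenyl group, later cleaved to the aldehyde) and the C5–C6 bond are cut. This leads to 3-methylcyclopent-2-en-1-one 1, whose carbonyl, α- and β-carbons are C4, C5 and C1. Asymmetric conjugate addition sets the quaternary centre, and trapping the enolate is the only regioselective access to C5.

## Roads not taken

**Alternative 1:** cut C8=C9 (ring-closing metathesis, the most obvious plan).
- Forward key step: the diene triol A1 (vinyl carbinol at C10, 2-methylallyl carbinol at C6) is closed to triol A2 with a ruthenium carbene.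
- Why the chosen plan is better: A1 needs two separate carbinol-forming additions and two alkene arms. The metathesis has to form a trisubstituted alkene next to a neopentyl-type carbinol and creates no stereocentre. A2 has two free secondary hydroxyls that must be differentiated before esterification. The chosen plan uses one reagent for C7–C9, sets C6 in the ring closure, leaves O6 as the only free secondary hydroxyl, and is two to three steps shorter.

**Alternative 2:** cut C1–C5 as a 1,2-shift in a decalin.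
- Forward key step: the symmetric triketone A3 is desymmetrised by Hajos–Parrish-type aldolisation to enedione A4. After isopropyl addition and oxygenation of C5/C6, a pinacol-type shift of C1 from C6 to C5 gives the hydroazulenone A5.
- Attraction: ring B with O6, O10 and C14 comes from a cheap symmetric dione.
- Why the chosen plan is better: a leaving group on C5 can only be installed anti to the angular methyl, and migration with inversion then leaves H5 on the methyl face. A5 is therefore cis-fused, and C5, now α to a ketone, offers no reliable correction. The C10 ketone would be reduced anti to the methyl (10β), and C8=C9 would still have to be introduced through an enone.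

**Alternative 3:** make and cleave a temporary C6–C10 bond.
- Forward key step: [2+2] photocycloaddition of 1 with the bis-silyloxy cyclopentene A6 gives cyclobutane A7. Desilylation and glycol cleavage open it to trione A8, which holds the whole ring system with oxygen on C6 and C10 after two operations.
- Why the chosen plan is better: the cyclobutane fixes the cis ring fusion. In A8, C5 lies between the C4 and C6 carbonyls, so its configuration and the C4/C6 distinction are lost. C10 is again reduced from the wrong face, the material is racemic, and isopropyl and C8=C9 remain to be added.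

Key step: step 9

Remark: 4, 5, 9 and 10 are carried as mixtures of C5 epimers (ring position 2), which converge in step 6.

Remark: 9–13 are drawn with the anti C9 configuration expected from the (E)-allylborane; C9 becomes sp2 in step 9.

Remark: the sense of induction of the copper catalyst (step 1) and of the borane (step 4) is taken from the accepted models; the antipodal ligand or borane is used if the opposite sense is found.

## Steps

Step 1
Reactants: 1 3-methylcyclopent-2-en-1-one
Product: 3 trimethyl{[(3R)-3-[(1E)-hex-1-en-1-yl]-3-methylcyclopent-1-en-1-yl]oxy}silane, via aluminium enolate 2 (not isolated)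
Conditions: (E)-n-BuCH=CH-Al(i-Bu)2 (from hex-1-yne, i-Bu2AlH, hexane, 50 °C), Cu(O2CC4H3S) (5 mol %), chiral phosphinamine ligand (6 mol %), Et2O, −30 °C; then MeLi, Me3SiCl, Et3N, −30 to 0 °C
Reagents that add atoms: (E)-hex-1-enyl(diisobutyl)aluminium CCCC/C=C/[Al](CC(C)C)CC(C)C; chlorotrimethylsilane C[Si](C)(C)Cl
Why: Copper-catalysed asymmetric conjugate addition of an alkenylalane to a β-substituted cyclic enone sets the quaternary C1 under catalyst control (3R); silylating the aluminium enolate in place fixes the enol double bond towards C5, the position that cannot be enolised selectively later.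

Step 2
Reactants: 3 trimethyl{[(3R)-3-[(1E)-hex-1-en-1-yl]-3-methylcyclopent-1-en-1-yl]oxy}silane
Product: 4 (3R)-2-(dimethoxymethyl)-3-[(1E)-hex-1-en-1-yl]-3-methylcyclopentan-1-one (C2 epimers)
Conditions: HC(OMe)3, TMSOTf (cat.), CH2Cl2, −78 °C
Reagents that add atoms: trimethyl orthoformate COC(OC)OC
Why: Mukaiyama-type alkylation of the silyl enol ether by the dimethoxycarbenium ion forms C5–C6 with C6 at the aldehyde level and already masked; the C5 configuration is left open because hexenyl and methyl on C1 differ too little, and is settled in step 6.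

Step 3
Reactants: 4 (3R)-2-(dimethoxymethyl)-3-[(1E)-hex-1-en-1-yl]-3-methylcyclopentan-1-one (C2 epimers)
Product: 5 (1S)-2-(dimethoxymethyl)-1-methyl-3-oxocyclopentane-1-carbaldehyde (C2 epimers)
Conditions: O3, CH2Cl2–MeOH, −78 °C; then Me2S, −78 °C to rt
Reagents that add atoms: ozone [O-][O+]=O
Why: Ozonolysis (Criegee cleavage, reductive work-up) of the only C=C bond turns the hexenyl group into the non-enolisable C10 aldehyde; ketone and acetal are inert.

Step 4
Reactants: 5 (1S)-2-(dimethoxymethyl)-1-methyl-3-oxocyclopentane-1-carbaldehyde (C2 epimers); 6 trimethyl(2-methylprop-2-en-1-yl)silane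
Product: 9 (3S)-2-(dimethoxymethyl)-3-[(1S,2R)-1-hydroxy-3-methyl-2-(trimethylsilyl)but-3-en-1-yl]-3-methylcyclopentan-1-one (C2 epimers), via allylborane 7 (not isolated), via borinate 8 (not isolated)
Conditions: 6, s-BuLi, TMEDA, THF, −78 to −30 °C; (+)-Ipc2BOMe, −78 °C; BF3·OEt2; then 5, −78 °C; NaOH, H2O2, 0 °C
Reagents that add atoms: none
Why: Deprotonation of 6, borylation at the terminus remote from silicon and BF3 activation give the (E)-γ-silylallylborane 7, which adds through its silicon-bearing carbon in a closed chair transition state (γ-silylallylboration). The Ipc groups from (−)-α-pinene direct the allyl unit to the Re face of C10 (O10 α; the descriptor is S in 9 because silicon raises the rank of C9), the (E)-geometry gives the anti C9, and the aldehyde reacts far faster than the hindered ketone.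

Step 5
Reactants: 9 (3S)-2-(dimethoxymethyl)-3-[(1S,2R)-1-hydroxy-3-methyl-2-(trimethylsilyl)but-3-en-1-yl]-3-methylcyclopentan-1-one (C2 epimers)
Product: 10 (3S)-3-[(1S,2R)-1-{[tert-butyl(dimethyl)silyl]oxy}-3-methyl-2-(trimethylsilyl)but-3-en-1-yl]-2-(dimethoxymethyl)-3-methylcyclopentan-1-one (C2 epimers)
Conditions: TBSOTf, 2,6-lutidine, CH2Cl2, −78 to 0 °C
Reagents that add atoms: tert-butyldimethylsilyl trifluoromethanesulfonate CC(C)(C)[Si](C)(C)OS(=O)(=O)C(F)(F)F
Why: Silylation of the hindered secondary carbinol with a silyl triflate; it blocks Peterson elimination of the β-hydroxysilane in steps 7 and 9 and keeps O10 apart from O6 for the esterification.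

Step 6
Reactants: 10 (3S)-3-[(1S,2R)-1-{[tert-butyl(dimethyl)silyl]oxy}-3-methyl-2-(trimethylsilyl)but-3-en-1-yl]-2-(dimethoxymethyl)-3-methylcyclopentan-1-one (C2 epimers)
Product: 11 (2S,3S)-3-[(1S,2R)-1-{[tert-butyl(dimethyl)silyl]oxy}-3-methyl-2-(trimethylsilyl)but-3-en-1-yl]-2-(dimethoxymethyl)-3-methylcyclopentan-1-one
Conditions: K2CO3, MeOH, rt
Reagents that add atoms: none
Why: Base-mediated epimerisation of the β-keto acetal at C5 (enolisation, with reversible loss and return of methoxide) is stereoconvergent: the acetal settles trans to the very large silyloxy-allylsilane arm on C1, i.e. cis to C15, which is the 2S ketone.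

Step 7
Reactants: 11 (2S,3S)-3-[(1S,2R)-1-{[tert-butyl(dimethyl)silyl]oxy}-3-methyl-2-(trimethylsilyl)but-3-en-1-yl]-2-(dimethoxymethyl)-3-methylcyclopentan-1-one
Product: 12 (1R,2R,3S)-3-[(1S,2R)-1-{[tert-butyl(dimethyl)silyl]oxy}-3-methyl-2-(trimethylsilyl)but-3-en-1-yl]-2-(dimethoxymethyl)-3-methyl-1-(propan-2-yl)cyclopentan-1-ol
Conditions: i-PrMgCl, CeCl3, THF, −78 to −20 °C
Reagents that add atoms: isopropylmagnesium chloride CC(C)[Mg]Cl
Why: Organocerium addition (Grignard reagent with CeCl3) to a hindered, enolisable ketone; isopropyl should enter the α-face, anti to the adjacent acetal on C5 and to the pseudo-axial C15 on C1, giving the β-hydroxyl at C4 (1R).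

Step 8
Reactants: 12 (1R,2R,3S)-3-[(1S,2R)-1-{[tert-butyl(dimethyl)silyl]oxy}-3-methyl-2-(trimethylsilyl)but-3-en-1-yl]-2-(dimethoxymethyl)-3-methyl-1-(propan-2-yl)cyclopentan-1-ol
Product: 13 (1R,2R,5S)-5-[(1S,2R)-1-{[tert-butyl(dimethyl)silyl]oxy}-3-methyl-2-(trimethylsilyl)but-3-en-1-yl]-2-hydroxy-5-methyl-2-(propan-2-yl)cyclopentane-1-carbaldehyde
Conditions: PPTS (cat.), acetone–H2O (10:1), 40 °C
Reagents that add atoms: water O
Why: Mild acid hydrolysis of the dimethyl acetal frees the C6 aldehyde; the weak acid should spare the silyl ether and the allylsilane, and the aldehyde is used at once because of its β-hydroxy (retro-aldol) relationship to C4.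

Step 9
Reactants: 13 (1R,2R,5S)-5-[(1S,2R)-1-{[tert-butyl(dimethyl)silyl]oxy}-3-methyl-2-(trimethylsilyl)but-3-en-1-yl]-2-hydroxy-5-methyl-2-(propan-2-yl)cyclopentane-1-carbaldehyde
Product: 14 (3R,3aS,4S,8R,8aS)-8-{[tert-butyl(dimethyl)silyl]oxy}-6,8a-dimethyl-3-(propan-2-yl)-1,2,3,3a,4,5,8,8a-octahydroazulene-3,4-diol
Conditions: TiCl4, 2,6-di-tert-butyl-4-methylpyridine, CH2Cl2, −78 °C; aq. NaHCO3
Reagents that add atoms: none
Why: Proposed new method: TiCl4 binds the C4 alkoxide and the C6 aldehyde in a six-membered chelate, the γ-carbon C7 of the allylsilane adds to C6, the charge building at C8 is tertiary and β to silicon, and loss of the silyl group from C9 (anti SE2′) leaves C8=C9. The closest known reactions are the intramolecular Hosomi–Sakurai carbocyclisation and the Lewis-acid annulation of β-silyloxy allylsilanes with aldehydes to dihydropyrans, where the tether also sits on the silicon-bearing carbon. Ring B closes in a 7-endo mode in which C7, C8 and C9 all become ring atoms, so the new double bond is endocyclic and necessarily cis. The only new stereocentre, C6, is controlled by C5: C7 is delivered from the C1 side and enters anti to the quaternary C4, with the titanium-bound oxygen on the open side anti to C1, which is the 6α (4S) carbinol. C9 loses its stereocentre, so the anti/syn outcome of step 4 does not matter. The step needs γ-regioselectivity (secured by the SE2′ path under Lewis acid), no Peterson-type loss of O10 (secured by the silyl ether and by a reactive conformer in which C10–O is gauche to C9–Si), and no protodesilylation (secured by the hindered pyridine base).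

Step 10
Reactants: 14 (3R,3aS,4S,8R,8aS)-8-{[tert-butyl(dimethyl)silyl]oxy}-6,8a-dimethyl-3-(propan-2-yl)-1,2,3,3a,4,5,8,8a-octahydroazulene-3,4-diol; 15 4-methoxybenzoyl chloride
Product: 16 (3R,3aS,4S,8R,8aS)-8-{[tert-butyl(dimethyl)silyl]oxy}-3-hydroxy-6,8a-dimethyl-3-(propan-2-yl)-1,2,3,3a,4,5,8,8a-octahydroazulen-4-yl 4-methoxybenzoate
Conditions: 15, DMAP, Et3N, CH2Cl2, 0 °C to rt
Reagents that add atoms: none
Why: DMAP-catalysed acylation of the only free secondary hydroxyl (O6); the tertiary O4 does not react and O10 is silylated, so no selectivity problem arises.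

Step 11
Reactants: 16 (3R,3aS,4S,8R,8aS)-8-{[tert-butyl(dimethyl)silyl]oxy}-3-hydroxy-6,8a-dimethyl-3-(propan-2-yl)-1,2,3,3a,4,5,8,8a-octahydroazulen-4-yl 4-methoxybenzoate
Product: 17 (3R,3aS,4S,8R,8aS)-3,8-dihydroxy-6,8a-dimethyl-3-(propan-2-yl)-1,2,3,3a,4,5,8,8a-octahydroazulen-4-yl 4-methoxybenzoate
Conditions: HF·pyridine, pyridine, THF, 0 °C to rt
Reagents that add atoms: none
Why: Fluoride cleavage of the allylic silyl ether under buffered conditions should leave the aryl ester, the tertiary alcohol and the allylic C10–O bond untouched and give the target.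

## Compound list

1 | 3-methylcyclopent-2-en-1-one | CC1=CC(=O)CC1 | starting material
2 | diisobutylaluminium (3R)-3-[(1E)-hex-1-en-1-yl]-3-methylcyclopent-1-en-1-olate | CCCC/C=C/[C@@]1(C)CCC(O[Al](CC(C)C)CC(C)C)=C1 | intermediate
3 | trimethyl{[(3R)-3-[(1E)-hex-1-en-1-yl]-3-methylcyclopent-1-en-1-yl]oxy}silane | CCCC/C=C/[C@@]1(C)CCC(O[Si](C)(C)C)=C1 | intermediate
4 | (3R)-2-(dimethoxymethyl)-3-[(1E)-hex-1-en-1-yl]-3-methylcyclopentan-1-one (C2 epimers) | CCCC/C=C/[C@@]1(C)CCC(=O)C1C(OC)OC | intermediate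
5 | (1S)-2-(dimethoxymethyl)-1-methyl-3-oxocyclopentane-1-carbaldehyde (C2 epimers) | O=C[C@@]1(C)CCC(=O)C1C(OC)OC | intermediate
6 | trimethyl(2-methylprop-2-en-1-yl)silane | C=C(C)C[Si](C)(C)C | starting material
7 | bis[(1S,2R,3S,5S)-2,6,6-trimethylbicyclo[3.1.1]heptan-3-yl][(2E)-2-methyl-3-(trimethylsilyl)prop-2-en-1-yl]borane | C[Si](C)(C)/C=C(C)/CB([C@H]1C[C@H]2C[C@@H]([C@@H]1C)C2(C)C)[C@H]1C[C@H]2C[C@@H]([C@@H]1C)C2(C)C | intermediate
8 | (1S,2R)-1-[(1S)-2-(dimethoxymethyl)-1-methyl-3-oxocyclopentyl]-3-methyl-2-(trimethylsilyl)but-3-en-1-yl bis[(1S,2R,3S,5S)-2,6,6-trimethylbicyclo[3.1.1]heptan-3-yl]borinate (C2 epimers of the ring) | C=C(C)[C@@H]([Si](C)(C)C)[C@@H](OB([C@H]1C[C@H]2C[C@@H]([C@@H]1C)C2(C)C)[C@H]1C[C@H]2C[C@@H]([C@@H]1C)C2(C)C)[C@@]1(C)CCC(=O)C1C(OC)OC | intermediate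
9 | (3S)-2-(dimethoxymethyl)-3-[(1S,2R)-1-hydroxy-3-methyl-2-(trimethylsilyl)but-3-en-1-yl]-3-methylcyclopentan-1-one (C2 epimers) | C=C(C)[C@@H]([Si](C)(C)C)[C@@H](O)[C@@]1(C)CCC(=O)C1C(OC)OC | intermediate
10 | (3S)-3-[(1S,2R)-1-{[tert-butyl(dimethyl)silyl]oxy}-3-methyl-2-(trimethylsilyl)but-3-en-1-yl]-2-(dimethoxymethyl)-3-methylcyclopentan-1-one (C2 epimers) | C=C(C)[C@@H]([Si](C)(C)C)[C@@H](O[Si](C)(C)C(C)(C)C)[C@@]1(C)CCC(=O)C1C(OC)OC | intermediate
11 | (2S,3S)-3-[(1S,2R)-1-{[tert-butyl(dimethyl)silyl]oxy}-3-methyl-2-(trimethylsilyl)but-3-en-1-yl]-2-(dimethoxymethyl)-3-methylcyclopentan-1-one | C=C(C)[C@@H]([Si](C)(C)C)[C@@H](O[Si](C)(C)C(C)(C)C)[C@@]1(C)CCC(=O)[C@@H]1C(OC)OC | intermediate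
12 | (1R,2R,3S)-3-[(1S,2R)-1-{[tert-butyl(dimethyl)silyl]oxy}-3-methyl-2-(trimethylsilyl)but-3-en-1-yl]-2-(dimethoxymethyl)-3-methyl-1-(propan-2-yl)cyclopentan-1-ol | C=C(C)[C@@H]([Si](C)(C)C)[C@@H](O[Si](C)(C)C(C)(C)C)[C@@]1(C)CC[C@@](O)(C(C)C)[C@@H]1C(OC)OC | intermediate
13 | (1R,2R,5S)-5-[(1S,2R)-1-{[tert-butyl(dimethyl)silyl]oxy}-3-methyl-2-(trimethylsilyl)but-3-en-1-yl]-2-hydroxy-5-methyl-2-(propan-2-yl)cyclopentane-1-carbaldehyde | C=C(C)[C@@H]([Si](C)(C)C)[C@@H](O[Si](C)(C)C(C)(C)C)[C@@]1(C)CC[C@@](O)(C(C)C)[C@@H]1C=O | intermediate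
14 | (3R,3aS,4S,8R,8aS)-8-{[tert-butyl(dimethyl)silyl]oxy}-6,8a-dimethyl-3-(propan-2-yl)-1,2,3,3a,4,5,8,8a-octahydroazulene-3,4-diol | O[C@H]1CC(C)=C[C@@H](O[Si](C)(C)C(C)(C)C)[C@@]2(C)CC[C@@](O)(C(C)C)[C@H]12 | intermediate
15 | 4-methoxybenzoyl chloride | COc1ccc(cc1)C(=O)Cl | starting material
16 | (3R,3aS,4S,8R,8aS)-8-{[tert-butyl(dimethyl)silyl]oxy}-3-hydroxy-6,8a-dimethyl-3-(propan-2-yl)-1,2,3,3a,4,5,8,8a-octahydroazulen-4-yl 4-methoxybenzoate | COc1ccc(C(=O)O[C@H]2CC(C)=C[C@@H](O[Si](C)(C)C(C)(C)C)[C@@]3(C)CC[C@@](O)(C(C)C)[C@H]23)cc1 | intermediate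
17 | (3R,3aS,4S,8R,8aS)-3,8-dihydroxy-6,8a-dimethyl-3-(propan-2-yl)-1,2,3,3a,4,5,8,8a-octahydroazulen-4-yl 4-methoxybenzoate | COc1ccc(C(=O)O[C@H]2CC(C)=C[C@@H](O)[C@@]3(C)CC[C@@](O)(C(C)C)[C@H]23)cc1 | target

## Step count and risks

Total steps: 11. Longest linear sequence: 11 steps (1 to 17); 6 and 15 are purchased, and the alane and the borane are made in the reaction flask.

**Step 9 (key step, proposed new method).** Protodesilylation of the allylsilane, or ionisation with Peterson-type loss of the C10 silyloxy group, may outrun a seven-membered closure that has to bring a hindered aldehyde to a 1,1-disubstituted alkene. The addition could also show poor facial selectivity at C6. The fallback uses known reactions, sets out from 13 and comes back at 14: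
- Vinylmagnesium bromide with CeCl3 should add to the aldehyde under chelation through O4 to give (1R,2S,3S)-3-[(1S,2R)-1-{[tert-butyl(dimethyl)silyl]oxy}-3-methyl-2-(trimethylsilyl)but-3-en-1-yl]-2-[(1S)-1-hydroxyprop-2-en-1-yl]-3-methyl-1-(propan-2-yl)cyclopentan-1-ol F1.
- Ring-closing metathesis with the second-generation Grubbs catalyst should close C7=C8 and give the cyclic allylsilane (3R,3aS,4S,7R,8S,8aS)-8-{[tert-butyl(dimethyl)silyl]oxy}-6,8a-dimethyl-3-(propan-2-yl)-7-(trimethylsilyl)-1,2,3,3a,4,7,8,8a-octahydroazulene-3,4-diol F2.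
- Protodesilylation with allylic transposition (acid, SE2′) then moves the double bond to C8=C9 and gives 14.

**Step 4.** The bulky borane may add slowly to the neopentyl-type aldehyde, so that attack on the ring ketone or decay of the allylborane competes. The adjacent quaternary centre may erode reagent control at C10. The fallback abandons the boron–silicon linchpin, sets out from 5 and comes back at 14:
- A catalytic asymmetric Nozaki–Hiyama–Kishi vinylation (vinyl bromide, CrCl2, NiCl2 cat., chiral sulfonamide ligand), which leaves the ketone alone, should give (3S)-2-(dimethoxymethyl)-3-[(1R)-1-hydroxyprop-2-en-1-yl]-3-methylcyclopentan-1-one F3.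
- Silylation as in step 5 gives (3S)-3-[(1R)-1-{[tert-butyl(dimethyl)silyl]oxy}prop-2-en-1-yl]-2-(dimethoxymethyl)-3-methylcyclopentan-1-one F4.
- Equilibration as in step 6 gives its (2S,3S) isomer (2S,3S)-3-[(1R)-1-{[tert-butyl(dimethyl)silyl]oxy}prop-2-en-1-yl]-2-(dimethoxymethyl)-3-methylcyclopentan-1-one F5.
- Isopropyl addition as in step 7 gives (1R,2R,3S)-3-[(1R)-1-{[tert-butyl(dimethyl)silyl]oxy}prop-2-en-1-yl]-2-(dimethoxymethyl)-3-methyl-1-(propan-2-yl)cyclopentan-1-ol F6.
- Hydrolysis as in step 8 gives (1R,2R,5S)-5-[(1R)-1-{[tert-butyl(dimethyl)silyl]oxy}prop-2-en-1-yl]-2-hydroxy-5-methyl-2-(propan-2-yl)cyclopentane-1-carbaldehyde F7.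
- Reagent-controlled 2-methylallylboration with an Ipc2B reagent gives (1R,2S,3S)-3-[(1R)-1-{[tert-butyl(dimethyl)silyl]oxy}prop-2-en-1-yl]-2-[(1S)-1-hydroxy-3-methylbut-3-en-1-yl]-3-methyl-1-(propan-2-yl)cyclopentan-1-ol F8.
- Ring-closing metathesis with the second-generation Grubbs catalyst forms C8=C9 and gives 14.

**Step 7.** The isopropyl group may add from the β-face if the large arm on C1 folds over the α-face, and enolisation or hydride transfer may compete with addition. The fallback replaces kinetic face control by thermodynamic control, sets out from 11 and comes back at 13: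
- If the C4 epimer (1S,2R,3S)-3-[(1S,2R)-1-{[tert-butyl(dimethyl)silyl]oxy}-3-methyl-2-(trimethylsilyl)but-3-en-1-yl]-2-(dimethoxymethyl)-3-methyl-1-(propan-2-yl)cyclopentan-1-ol F9 forms, it is hydrolysed as in step 8 to (1R,2S,5S)-5-[(1S,2R)-1-{[tert-butyl(dimethyl)silyl]oxy}-3-methyl-2-(trimethylsilyl)but-3-en-1-yl]-2-hydroxy-5-methyl-2-(propan-2-yl)cyclopentane-1-carbaldehyde F10.
- F10 is equilibrated by reversible retro-aldol/aldol reaction (catalytic amine base). The arrangement of 13 (formyl trans to both neighbouring bulky groups, hydroxyl cis to formyl) is expected to be the most stable.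

**Step 1.** Proton exchange between the aluminium enolate and product ketone during silylation would erase the regiochemistry needed in step 2, and enantio-induction may be incomplete for the five-membered enone. The fallback separates trapping from C–C bond formation, sets out from 1 and comes back at 4:
- The enolate is quenched with acetic anhydride to the isolable enol acetate (3R)-3-[(1E)-hex-1-en-1-yl]-3-methylcyclopent-1-en-1-yl acetate F11.
- MeLi regenerates the lithium enolate, and Claisen formylation with methyl formate gives (2R)-2-[(1E)-hex-1-en-1-yl]-2-methyl-5-oxocyclopentane-1-carbaldehyde F12 (enol tautomers).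
- Acetalisation (HC(OMe)3, MeOH, acid catalyst) gives 4.

## Further compounds

F1 | step 9 | (1R,2S,3S)-3-[(1S,2R)-1-{[tert-butyl(dimethyl)silyl]oxy}-3-methyl-2-(trimethylsilyl)but-3-en-1-yl]-2-[(1S)-1-hydroxyprop-2-en-1-yl]-3-methyl-1-(propan-2-yl)cyclopentan-1-ol | C=C(C)[C@@H]([Si](C)(C)C)[C@@H](O[Si](C)(C)C(C)(C)C)[C@@]1(C)CC[C@@](O)(C(C)C)[C@@H]1[C@@H](O)C=C
F2 | step 9 | (3R,3aS,4S,7R,8S,8aS)-8-{[tert-butyl(dimethyl)silyl]oxy}-6,8a-dimethyl-3-(propan-2-yl)-7-(trimethylsilyl)-1,2,3,3a,4,7,8,8a-octahydroazulene-3,4-diol | O[C@H]1C=C(C)[C@@H]([Si](C)(C)C)[C@@H](O[Si](C)(C)C(C)(C)C)[C@@]2(C)CC[C@@](O)(C(C)C)[C@H]12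
F3 | step 4 | (3S)-2-(dimethoxymethyl)-3-[(1R)-1-hydroxyprop-2-en-1-yl]-3-methylcyclopentan-1-one (C2 epimers) | C=C[C@@H](O)[C@@]1(C)CCC(=O)C1C(OC)OC
F4 | step 4 | (3S)-3-[(1R)-1-{[tert-butyl(dimethyl)silyl]oxy}prop-2-en-1-yl]-2-(dimethoxymethyl)-3-methylcyclopentan-1-one (C2 epimers) | C=C[C@@H](O[Si](C)(C)C(C)(C)C)[C@@]1(C)CCC(=O)C1C(OC)OC
F5 | step 4 | (2S,3S)-3-[(1R)-1-{[tert-butyl(dimethyl)silyl]oxy}prop-2-en-1-yl]-2-(dimethoxymethyl)-3-methylcyclopentan-1-one | C=C[C@@H](O[Si](C)(C)C(C)(C)C)[C@@]1(C)CCC(=O)[C@@H]1C(OC)OC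
F6 | step 4 | (1R,2R,3S)-3-[(1R)-1-{[tert-butyl(dimethyl)silyl]oxy}prop-2-en-1-yl]-2-(dimethoxymethyl)-3-methyl-1-(propan-2-yl)cyclopentan-1-ol | C=C[C@@H](O[Si](C)(C)C(C)(C)C)[C@@]1(C)CC[C@@](O)(C(C)C)[C@@H]1C(OC)OC
F7 | step 4 | (1R,2R,5S)-5-[(1R)-1-{[tert-butyl(dimethyl)silyl]oxy}prop-2-en-1-yl]-2-hydroxy-5-methyl-2-(propan-2-yl)cyclopentane-1-carbaldehyde | C=C[C@@H](O[Si](C)(C)C(C)(C)C)[C@@]1(C)CC[C@@](O)(C(C)C)[C@@H]1C=O
F8 | step 4 | (1R,2S,3S)-3-[(1R)-1-{[tert-butyl(dimethyl)silyl]oxy}prop-2-en-1-yl]-2-[(1S)-1-hydroxy-3-methylbut-3-en-1-yl]-3-methyl-1-(propan-2-yl)cyclopentan-1-ol | C=C[C@@H](O[Si](C)(C)C(C)(C)C)[C@@]1(C)CC[C@@](O)(C(C)C)[C@@H]1[C@@H](O)CC(C)=C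
F9 | step 7 | (1S,2R,3S)-3-[(1S,2R)-1-{[tert-butyl(dimethyl)silyl]oxy}-3-methyl-2-(trimethylsilyl)but-3-en-1-yl]-2-(dimethoxymethyl)-3-methyl-1-(propan-2-yl)cyclopentan-1-ol | C=C(C)[C@@H]([Si](C)(C)C)[C@@H](O[Si](C)(C)C(C)(C)C)[C@@]1(C)CC[C@](O)(C(C)C)[C@@H]1C(OC)OC
F10 | step 7 | (1R,2S,5S)-5-[(1S,2R)-1-{[tert-butyl(dimethyl)silyl]oxy}-3-methyl-2-(trimethylsilyl)but-3-en-1-yl]-2-hydroxy-5-methyl-2-(propan-2-yl)cyclopentane-1-carbaldehyde | C=C(C)[C@@H]([Si](C)(C)C)[C@@H](O[Si](C)(C)C(C)(C)C)[C@@]1(C)CC[C@](O)(C(C)C)[C@@H]1C=O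
F11 | step 1 | (3R)-3-[(1E)-hex-1-en-1-yl]-3-methylcyclopent-1-en-1-yl acetate | CCCC/C=C/[C@@]1(C)CCC(OC(C)=O)=C1
F12 | step 1 | (2R)-2-[(1E)-hex-1-en-1-yl]-2-methyl-5-oxocyclopentane-1-carbaldehyde (enol tautomers) | CCCC/C=C/[C@@]1(C)CCC(=O)C1C=O
A1 | alternative 1 | (1R,2S,3S)-2-[(1S)-1-hydroxy-3-methylbut-3-en-1-yl]-3-[(1R)-1-hydroxyprop-2-en-1-yl]-3-methyl-1-(propan-2-yl)cyclopentan-1-ol | C=C[C@@H](O)[C@@]1(C)CC[C@@](O)(C(C)C)[C@@H]1[C@@H](O)CC(C)=C
A2 | alternative 1 | (3R,3aS,4S,8R,8aS)-6,8a-dimethyl-3-(propan-2-yl)-1,2,3,3a,4,5,8,8a-octahydroazulene-3,4,8-triol | O[C@H]1CC(C)=C[C@@H](O)[C@@]2(C)CC[C@@](O)(C(C)C)[C@H]12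
A3 | alternative 2 | 2,5-dimethyl-2-(3-oxobutyl)cyclohexane-1,3-dione | CC(=O)CCC1(C)C(=O)CC(C)CC1=O
A4 | alternative 2 | (4aS)-4a,7-dimethyl-4,4a,7,8-tetrahydronaphthalene-2,5(3H,6H)-dione (C7 epimers) | CC1CC(=O)[C@@]2(C)CCC(=O)C=C2C1
A5 | alternative 2 | (3R,3aS,8aS)-3-hydroxy-6,8a-dimethyl-3-(propan-2-yl)octahydroazulene-4,8-dione, cis-fused (C6 epimers) | CC1CC(=O)[C@@]2(C)CC[C@@](O)(C(C)C)[C@H]2C(=O)C1
A6 | alternative 3 | [(4-methylcyclopent-1-ene-1,2-diyl)bis(oxy)]bis(trimethylsilane) | CC1CC(O[Si](C)(C)C)=C(O[Si](C)(C)C)C1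
A7 | alternative 3 | racemic cis,anti,cis-1,4-dimethyl-2,6-bis[(trimethylsilyl)oxy]tricyclo[5.3.0.0(2,6)]decan-8-one (C4 epimers, one enantiomer drawn) | CC1C[C@]2(O[Si](C)(C)C)[C@H]3C(=O)CC[C@@]3(C)[C@]2(O[Si](C)(C)C)C1
A8 | alternative 3 | racemic cis-fused 6,8a-dimethylhexahydroazulene-3,4,8-trione (C6 epimers, one enantiomer drawn) | CC1CC(=O)[C@@]2(C)CCC(=O)[C@H]2C(=O)C1
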